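The target is an achiral 2-alkyl-1,4-benzoquinone. Its ring holds one alkene with no substituent, C5=C6, which sits between the carbonyl carbons C4 and C1, and the plan cuts exactly this bond. At the alcohol oxidation level, C1 and C4 become two vinyl carbinols on a 2-nonadecylsuccinaldehyde core, that is, the acyclic 4-nonadecylocta-1,7-diene-3,6-diol. Ring-closing metathesis of its two terminal vinyl groups makes C5=C6 and the only carbocycle in one operation, with ethylene as the sole by-product. Oxidation, aromatising tautomerisation and a final hydroquinone oxidation then remove every stereocentre, so all diastereomers are carried together. The C19 chain comes from a C18 Grignard reagent and the methylene carbon of dimethyl itaconate.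

Key step: step 5

Remark: the target has no stereocentre. Every sp3 stereocentre on the way is formed without control and erased before the end, so racemates and diastereomer mixtures are carried on and the SMILES carry no stereodescriptors.

Step 1
Reactants: 1 1-bromooctadecane; 2 dimethyl itaconate
Product: 5 dimethyl 2-nonadecylbutanedioate (racemic), via octadecylmagnesium bromide 3 (not isolated), via silyl ketene acetal 4 (not isolated)
Conditions: Mg, THF, 45 °C; the solution is added slowly to 2, CuI·2LiCl (10 mol%), Me3SiCl (2.2 equiv), THF, −40 → 0 °C; dilute aq. HCl/NH4Cl
Reagents that add atoms: magnesium, [Mg] (enters intermediate 3 only); chlorotrimethylsilane, C[Si](C)(C)Cl (enters intermediate 4 only); no atom of either remains in 5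
Why: Copper-catalysed, Me3SiCl-accelerated 1,4-addition of a Grignard reagent (Kharasch-type conjugate addition) to an α-substituted acrylate: the alkylcopper species attacks the unhindered terminal CH2 of 2, Me3SiCl traps the enolate as 4 before it can attack an ester or a second molecule of 2, and unselective C-protonation on work-up gives racemic 5, whose stereocentre is erased in step 6.

Step 2
Reactants: 5 dimethyl 2-nonadecylbutanedioate
Product: 6 2-nonadecylbutane-1,4-diol (racemic)
Conditions: LiAlH4, THF, 0 °C → reflux; H2O/aq. NaOH work-up
Reagents that add atoms: none
Why: Standard LiAlH4 reduction of esters to primary alcohols; the saturated chain is the only other functionality and the stereocentre is untouched.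

Step 3
Reactants: 6 2-nonadecylbutane-1,4-diol
Product: 7 2-nonadecylbutanedial (racemic, used crude at once)
Conditions: (COCl)2, DMSO, CH2Cl2–THF, −78 → −50 °C; Et3N, → 0 °C; neutral aqueous work-up
Reagents that add atoms: none
Why: Swern oxidation: both hydroxyls become alkoxysulfonium ions before base is added, so no free hydroxy aldehyde exists that could close to a lactol and be oxidised to a lactone, which is the usual failure of other oxidants with 1,4-diols.

Step 4
Reactants: 7 2-nonadecylbutanedial; 8 vinylmagnesium bromide
Product: 9 4-nonadecylocta-1,7-diene-3,6-diol (mixture of diastereomers)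
Conditions: 8 (4 equiv), THF, −40 °C → rt; aq. NH4Cl
Reagents that add atoms: vinylmagnesium bromide (compound 8), C=C[Mg]Br
Why: Twofold 1,2-addition of a Grignard reagent to aldehydes, the reaction that also turns succinaldehyde into octa-1,7-diene-3,6-diol; excess reagent and warming open any magnesium lactolate formed after the first addition, and the two new carbinol centres are deliberately set without control because they become carbonyl carbons in step 6.

Step 5
Reactants: 9 4-nonadecylocta-1,7-diene-3,6-diol
Product: 10 5-nonadecylcyclohex-2-ene-1,4-diol (mixture of diastereomers)
Conditions: second-generation Grubbs catalyst RuCl2(=CHPh)(PCy3)(H2IMes) (3 mol%), 1,4-benzoquinone (10 mol%), CH2Cl2 (5 mM), 40 °C, Ar purge, 1–2 h; filtration through silica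
Reagents that add atoms: none
Why: Ring-closing olefin metathesis by the Chauvin mechanism: the ruthenium benzylidene exchanges with one vinyl group through [2+2] cycloaddition and cycloreversion of a ruthenacyclobutane, the new alkylidene is captured intramolecularly by the other vinyl group, and a second cycloreversion releases the ring alkene and Ru=CH2, which carries the cycle on. Closure of free or O-protected octa-1,7-diene-3,6-diols to cyclohex-2-ene-1,4-diols is an established use of this reaction. The single carbocycle closes as a six-membered ring by joining C2 and C7 of the diene while both terminal CH2 groups leave as ethylene, so the new bond is the future C5=C6 of the quinone and can only be Z. No stereocentre is created, the three existing ones are untouched, and both cis- and trans-diol isomers can adopt the half-chair ring, so the whole mixture converges. The step needs cyclisation to beat acyclic oligomerisation and ruthenium hydride isomerisation of the allylic carbinols to ketones. The first is secured by the strain-free ring size, two monosubstituted alkenes, high dilution and ethylene removal; the second by the rate-accelerating free allylic hydroxyls (deliberately left unprotected), the short reaction time and 1,4-benzoquinone as hydride scavenger.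

Step 6
Reactants: 10 5-nonadecylcyclohex-2-ene-1,4-diol
Product: 12 2-nonadecylbenzene-1,4-diol, via 5-nonadecylcyclohex-2-ene-1,4-dione 11 (not isolated)
Conditions: Dess–Martin periodinane (2.4 equiv), CH2Cl2, 0 °C → rt; aq. NaHCO3 wash; the dried CH2Cl2 layer is treated directly with TsOH·H2O (5 mol%), rt, Ar
Reagents that add atoms: none
Why: Dess–Martin oxidation of the two secondary allylic alcohols gives ene-dione 11, the non-aromatic diketo tautomer of a hydroquinone, and acid-catalysed double enolisation (the aromatisation used for quinone Diels–Alder adducts) is driven by the gain of aromaticity and removes the last stereocentre at C5.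

Step 7
Reactants: 12 2-nonadecylbenzene-1,4-diol
Product: 13 2-nonadecylcyclohexa-2,5-diene-1,4-dione (target)
Conditions: Ag2O (2 equiv), Et2O, rt, dark; filtration through Celite
Reagents that add atoms: none
Why: Classical Ag2O oxidation of a hydroquinone to the 1,4-benzoquinone under neutral, non-aqueous conditions, to which the alkyl chain is inert and after which only filtration is needed.

Compound list
1 | 1-bromooctadecane | CCCCCCCCCCCCCCCCCCBr | starting material
2 | dimethyl itaconate (dimethyl 2-methylidenebutanedioate) | C=C(CC(=O)OC)C(=O)OC | starting material
3 | octadecylmagnesium bromide (not isolated) | CCCCCCCCCCCCCCCCCC[Mg]Br | intermediate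
4 | methyl 3-[methoxy(trimethylsilyloxy)methylidene]docosanoate, silyl ketene acetal, E/Z mixture (not isolated) | CCCCCCCCCCCCCCCCCCCC(CC(=O)OC)=C(OC)O[Si](C)(C)C | intermediate
5 | dimethyl 2-nonadecylbutanedioate (racemic) | CCCCCCCCCCCCCCCCCCCC(CC(=O)OC)C(=O)OC | intermediate
6 | 2-nonadecylbutane-1,4-diol (racemic) | CCCCCCCCCCCCCCCCCCCC(CCO)CO | intermediate
7 | 2-nonadecylbutanedial (racemic) | CCCCCCCCCCCCCCCCCCCC(CC=O)C=O | intermediate
8 | vinylmagnesium bromide | C=C[Mg]Br | starting material
9 | 4-nonadecylocta-1,7-diene-3,6-diol (mixture of diastereomers) | CCCCCCCCCCCCCCCCCCCC(CC(O)C=C)C(O)C=C | intermediate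
10 | 5-nonadecylcyclohex-2-ene-1,4-diol (mixture of diastereomers) | CCCCCCCCCCCCCCCCCCCC1CC(O)C=CC1O | intermediate
11 | 5-nonadecylcyclohex-2-ene-1,4-dione (racemic, not isolated) | CCCCCCCCCCCCCCCCCCCC1CC(=O)C=CC1=O | intermediate
12 | 2-nonadecylbenzene-1,4-diol | CCCCCCCCCCCCCCCCCCCc1cc(O)ccc1O | intermediate
13 | 2-nonadecylcyclohexa-2,5-diene-1,4-dione | CCCCCCCCCCCCCCCCCCCC1=CC(=O)C=CC1=O | target

Total step count: 7. Longest linear sequence: 7 steps (from 1 or 2 to 13).

Steps most likely to fail

Step 5. Ruthenium hydride species from catalyst decay may shift the double bonds of the free allylic carbinols. The carbinols may also shorten the life of the alkylidene, so that closure stalls and intermolecular metathesis takes over. The fallback closes the ring on a masked substrate that cannot isomerise to a ketone. It sets out from 9, which is acetylated on both oxygens (Ac2O, pyridine, DMAP cat., CH2Cl2, rt) to 4-nonadecylocta-1,7-diene-3,6-diyl diacetate F1. This diene is cyclised with RuCl2(=CHPh)(PCy3)(H2IMes) in dilute CH2Cl2 at 40 °C to 5-nonadecylcyclohex-2-ene-1,4-diyl diacetate F2. Transesterification (K2CO3 cat., MeOH–THF, rt) brings the material back to the route at 10.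

Step 1. The basic organometallic may deprotonate the doubly activated CH2 of 2 and cause double-bond migration. Direct attack at an ester or anionic oligomerisation of the acceptor may also compete with the 1,4-addition. The fallback replaces the polar addition by a radical (Giese) addition. It sets out from 1, which is converted by Finkelstein exchange (NaI, acetone, reflux) into 1-iodooctadecane F3. Slow addition of (Me3Si)3SiH and AIBN to F3 and excess 2 in toluene at 80 °C lets the nucleophilic primary radical add to the CH2 terminus. The hindered tertiary α-ester radical propagates poorly and instead takes hydrogen from the silane. The route is rejoined at 5.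

Step 3. The waxy diol may be incompletely activated at low temperature, which allows lactol formation. The free dialdehyde may also self-condense, hydrate or cyclodehydrate during isolation. The fallback never liberates the dialdehyde. It sets out from 5, which is treated with iBu2AlH (2.1 equiv, toluene–CH2Cl2, −78 °C) to give 1,4-bis(diisobutylaluminiooxy)-1,4-dimethoxy-2-nonadecylbutane F4. Reagent 8 (5 equiv) is added at −78 °C before warming to 0 °C, so each aldehyde group released by collapse of the hemiacetal is captured at once. The route is rejoined at 9, and 6 and 7 are bypassed.

Further compounds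
F1 | step 5 | 4-nonadecylocta-1,7-diene-3,6-diyl diacetate (mixture of diastereomers) | CCCCCCCCCCCCCCCCCCCC(CC(OC(C)=O)C=C)C(OC(C)=O)C=C
F2 | step 5 | 5-nonadecylcyclohex-2-ene-1,4-diyl diacetate (mixture of diastereomers) | CCCCCCCCCCCCCCCCCCCC1CC(OC(C)=O)C=CC1OC(C)=O
F3 | step 1 | 1-iodooctadecane | CCCCCCCCCCCCCCCCCCI
F4 | step 3 | 1,4-bis(diisobutylaluminiooxy)-1,4-dimethoxy-2-nonadecylbutane (mixture of diastereomers) | CCCCCCCCCCCCCCCCCCCC(CC(OC)O[Al](CC(C)C)CC(C)C)C(OC)O[Al](CC(C)C)CC(C)C
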